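**Assumption:** the target is taken exactly as the SMILES encodes it, (2R,9'R)-9'-hydroxy-δ-tocotrienol; commercial (R)-(−)-linalool and methyl (R)-glycidate are assumed to be of high ee.

## Retrosynthetic overview

1. C6'–C7' is cut last: Ni-catalysed decarboxylative alkenylation of chroman acid **10** with vinyl iodide **15**, then global desilylation.
2. Acid **10** comes from an Ireland–Claisen [3,3] rearrangement of allylic acetate **9**, which forms C5'–C6' and sets the 3'E olefin; **9** comes from prenyl chroman **7** via aldehyde **8**.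
3. The dihydropyran ring of the chroman is the only ring formed (the benzene ring is bought). It is closed by Pd C–O coupling of tertiary alcohol **6**, which comes from B-alkyl Suzuki coupling of (R)-linalool with bromo-iodoarene **4**. C2 is the linalool stereocentre, its C–O bond never broken.
4. Vinyl iodide **15** comes from Negishi carboalumination of alkyne **14**, made from methyl (R)-glycidate by cuprate opening; C9' is the glycidate stereocentre.

## Route

**Step 1**
Reactants: **1** 4-amino-3-methylphenol
Product: **2** 2-methyl-4-[(triisopropylsilyl)oxy]aniline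
Conditions: TIPSCl, imidazole, DMF, rt
Reagents that add atoms: TIPSCl, CC(C)[Si](Cl)(C(C)C)C(C)C
Why: Selective O-silylation of the phenol gives a base- and heat-stable aryl silyl ether that survives to the final fluoride deprotection.

**Step 2**
Reactants: **2**
Product: **3** 2-iodo-6-methyl-4-[(triisopropylsilyl)oxy]aniline
Conditions: NIS, MeCN, 0 °C to rt
Reagents that add atoms: N-iodosuccinimide, O=C1CCC(=O)N1I
Why: Electrophilic aromatic iodination goes to the only free position ortho to the strongly activating NH2 (para is blocked).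

**Step 3**
Reactants: **3**
Product: **4** (4-bromo-3-iodo-5-methylphenoxy)triisopropylsilane
Conditions: t-BuONO, CuBr2, MeCN, 0 to 60 °C
Reagents that add atoms: CuBr2, Br[Cu]Br
Why: Sandmeyer bromination replaces NH2 by Br, giving an arene with a reactive C–I for C–C coupling next to a less reactive C–Br for the later C–O closure.

**Step 4**
Reactants: **5** (R)-(−)-linalool; **4**
Product: **6** (3R)-1-{2-bromo-3-methyl-5-[(triisopropylsilyl)oxy]phenyl}-3,7-dimethyloct-6-en-3-ol
Conditions: 9-BBN (2.2 equiv), THF, 0 °C to rt; then **4**, PdCl2(dppf) (5 mol%), aq. K3PO4, DMF, rt to 45 °C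
Reagents that add atoms: none (9-BBN supplies only H)
Why: 9-BBN hydroborates only the monosubstituted vinyl group, and the B-alkyl Suzuki–Miyaura coupling occurs at C–I in preference to the hindered C–Br; the carbinol stereocentre is not involved.

**Step 5**
Reactants: **6**
Product: **7** triisopropyl{[(2R)-2,8-dimethyl-2-(4-methylpent-3-en-1-yl)-3,4-dihydro-2H-chromen-6-yl]oxy}silane
Conditions: Pd(OAc)2 (5 mol%), t-BuXPhos (achiral), Cs2CO3, toluene, 80 °C
Reagents that add atoms: none
Why: Buchwald-type intramolecular Pd-catalysed aryl etherification of a tertiary alcohol (no β-hydride) forms O1–C8a, so the C2–O bond is untouched and the linalool configuration is retained as 2R.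

**Step 6**
Reactants: **7**
Product: **8** 3-{(2S)-2,8-dimethyl-6-[(triisopropylsilyl)oxy]-3,4-dihydro-2H-chromen-2-yl}propanal (same spatial arrangement; descriptor changes by CIP priority only)
Conditions: OsO4 (2 mol%), NaIO4, 2,6-lutidine, dioxane/H2O, rt
Reagents that add atoms: NaIO4, [Na+].[O-]I(=O)(=O)=O, with cat. OsO4, O=[Os](=O)(=O)=O (aldehyde oxygen)
Why: Lemieux–Johnson cleavage of the only C=C gives the aldehyde without touching the electron-rich arene.

**Step 7**
Reactants: **8**
Product: **9** 5-{(2S)-2,8-dimethyl-6-[(triisopropylsilyl)oxy]-3,4-dihydro-2H-chromen-2-yl}-2-methylpent-1-en-3-yl acetate (about 1:1 at the carbinol carbon, which is destroyed in Step 8)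
Conditions: isopropenylmagnesium bromide, THF, −78 to 0 °C; then Ac2O, DMAP, 0 °C to rt
Reagents that add atoms: isopropenylmagnesium bromide, CC(=C)[Mg]Br; acetic anhydride, CC(=O)OC(C)=O
Why: Grignard 1,2-addition followed by in-situ acylation of the magnesium alkoxide gives the allylic acetate needed for the Claisen step.

**Step 8 (key step)**
Reactants: **9**
Product: **10** (4E)-7-{(2R)-2,8-dimethyl-6-[(triisopropylsilyl)oxy]-3,4-dihydro-2H-chromen-2-yl}-4-methylhept-4-enoic acid
Conditions: LDA, THF, −78 °C; TMSCl; warm to rt, then 60 °C; aq. HCl work-up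
Reagents that add atoms: none
Why: Ireland–Claisen [3,3]-sigmatropic rearrangement of the silyl ketene acetal through a chair transition state with the carbinol substituent equatorial forms the C5'–C6' bond and the (E)-trisubstituted 3',4'-olefin; both carbinol epimers converge on the same product.

**Step 9**
Reactants: **11** methyl (R)-glycidate
Product: **12** methyl (2R)-2-hydroxy-5-methylhex-4-enoate
Conditions: 2-methyl-1-propenylmagnesium bromide, CuI (10 mol%), THF, −40 °C
Reagents that add atoms: 2-methyl-1-propenylmagnesium bromide, CC(C)=C[Mg]Br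
Why: Cu-catalysed SN2 epoxide opening occurs at the unsubstituted C3, so the bought C2 stereocentre (the future C9') is untouched.

**Step 10**
Reactants: **12**
Product: **13** methyl (2R)-2-[(tert-butyldimethylsilyl)oxy]-5-methylhex-4-enoate
Conditions: TBSCl, imidazole, DMF, rt
Reagents that add atoms: TBSCl, CC(C)(C)[Si](C)(C)Cl
Why: Silyl protection of the secondary alcohol, needed for the organometallic steps that follow.

**Step 11**
Reactants: **13**
Product: **14** (R)-tert-butyl[(6-methylhept-5-en-1-yn-3-yl)oxy]dimethylsilane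
Conditions: DIBAL-H (1.05 equiv), CH2Cl2, −78 °C; then MeOH, K2CO3, Ohira–Bestmann reagent, −78 °C to rt
Reagents that add atoms: dimethyl (1-diazo-2-oxopropyl)phosphonate, CC(=O)C(=[N+]=[N-])P(=O)(OC)OC (terminal alkyne carbon)
Why: One-pot partial reduction to the α-silyloxy aldehyde and Seyferth–Gilbert/Ohira–Bestmann homologation gives the terminal alkyne under conditions that normally preserve α-silyloxy stereocentres.

**Step 12**
Reactants: **14**
Product: **15** (R,E)-tert-butyl[(1-iodo-2,6-dimethylhepta-1,5-dien-3-yl)oxy]dimethylsilane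
Conditions: AlMe3 (3 equiv), Cp2ZrCl2 (25 mol%), H2O (1 equiv), CH2Cl2, −20 °C; then I2, THF, −30 to 0 °C
Reagents that add atoms: trimethylaluminium, C[Al](C)C; iodine, II
Why: Negishi Zr-catalysed syn-carboalumination puts Me on the internal carbon and Al on the terminus, and iodinolysis with retention gives the (E)-vinyl iodide, fixing the 7'E geometry.

**Step 13**
Reactants: **10**; **15** (2 equiv)
Product: **16** triisopropyl({(2R)-2-[(3E,7E,9R)-9-[(tert-butyldimethylsilyl)oxy]-4,8,12-trimethyltrideca-3,7,11-trien-1-yl]-2,8-dimethyl-3,4-dihydro-2H-chromen-6-yl}oxy)silane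
Conditions: **10**, N-hydroxytetrachlorophthalimide, DIC, THF, rt (redox-active ester in situ); alkenylzinc from **15** (t-BuLi, Et2O, −78 °C; ZnCl2); Ni(acac)2 (10 mol%), 2,2'-bipyridine (10 mol%), THF/DMF, rt
Reagents that add atoms: none
Why: Ni-catalysed decarboxylative alkenylation of the redox-active ester (Baran-type) joins the primary C6' radical to the alkenylzinc with retention of olefin geometry; no stereocentre is touched.

**Step 14**
Reactants: **16**
Product: **17** sargachromanol C, (2R)-2-[(3E,7E,9R)-9-hydroxy-4,8,12-trimethyltrideca-3,7,11-trien-1-yl]-2,8-dimethyl-3,4-dihydro-2H-chromen-6-ol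
Conditions: TBAF, AcOH (buffer), THF, 0 °C to rt, under Ar
Reagents that add atoms: none
Why: Fluoride cleaves both the aryl TIPS and secondary TBS ethers under near-neutral conditions that leave the allylic alcohol, the olefins and the air-sensitive chromanol intact.

## Compound list

1 | 4-amino-3-methylphenol | Cc1cc(O)ccc1N | starting material
2 | 2-methyl-4-[(triisopropylsilyl)oxy]aniline | Cc1cc(O[Si](C(C)C)(C(C)C)C(C)C)ccc1N | intermediate
3 | 2-iodo-6-methyl-4-[(triisopropylsilyl)oxy]aniline | Cc1cc(O[Si](C(C)C)(C(C)C)C(C)C)cc(I)c1N | intermediate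
4 | (4-bromo-3-iodo-5-methylphenoxy)triisopropylsilane | Cc1cc(O[Si](C(C)C)(C(C)C)C(C)C)cc(I)c1Br | intermediate
5 | (R)-(−)-linalool | CC(C)=CCC[C@@](C)(O)C=C | starting material
6 | (3R)-1-{2-bromo-3-methyl-5-[(triisopropylsilyl)oxy]phenyl}-3,7-dimethyloct-6-en-3-ol | CC(C)=CCC[C@@](C)(O)CCc1cc(O[Si](C(C)C)(C(C)C)C(C)C)cc(C)c1Br | intermediate
7 | (2R)-2,8-dimethyl-2-(4-methylpent-3-enyl)-6-(TIPS-oxy)chroman | CC(C)=CCC[C@]1(C)CCc2cc(O[Si](C(C)C)(C(C)C)C(C)C)cc(C)c2O1 | intermediate
8 | 3-[(2S)-2,8-dimethyl-6-(TIPS-oxy)chroman-2-yl]propanal | O=CCC[C@]1(C)CCc2cc(O[Si](C(C)C)(C(C)C)C(C)C)cc(C)c2O1 | intermediate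
9 | 5-[(2S)-2,8-dimethyl-6-(TIPS-oxy)chroman-2-yl]-2-methylpent-1-en-3-yl acetate (epimer mixture at the carbinol) | C=C(C)C(OC(C)=O)CC[C@]1(C)CCc2cc(O[Si](C(C)C)(C(C)C)C(C)C)cc(C)c2O1 | intermediate
10 | (4E)-7-[(2R)-2,8-dimethyl-6-(TIPS-oxy)chroman-2-yl]-4-methylhept-4-enoic acid | OC(=O)CC/C(C)=C/CC[C@]1(C)CCc2cc(O[Si](C(C)C)(C(C)C)C(C)C)cc(C)c2O1 | intermediate
11 | methyl (R)-glycidate | COC(=O)[C@H]1CO1 | starting material
12 | methyl (2R)-2-hydroxy-5-methylhex-4-enoate | CC(C)=CC[C@@H](O)C(=O)OC | intermediate
13 | methyl (2R)-2-(TBS-oxy)-5-methylhex-4-enoate | CC(C)=CC[C@@H](O[Si](C)(C)C(C)(C)C)C(=O)OC | intermediate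
14 | (R)-tert-butyl[(6-methylhept-5-en-1-yn-3-yl)oxy]dimethylsilane | CC(C)=CC[C@@H](O[Si](C)(C)C(C)(C)C)C#C | intermediate
15 | (R,E)-tert-butyl[(1-iodo-2,6-dimethylhepta-1,5-dien-3-yl)oxy]dimethylsilane | CC(C)=CC[C@@H](O[Si](C)(C)C(C)(C)C)/C(C)=C/I | intermediate
16 | 6-O-TIPS, 9'-O-TBS sargachromanol C | CC(C)=CC[C@@H](O[Si](C)(C)C(C)(C)C)/C(C)=C/CC/C(C)=C/CC[C@]1(C)CCc2cc(O[Si](C(C)C)(C(C)C)C(C)C)cc(C)c2O1 | intermediate
17 | sargachromanol C | CC(C)=CC[C@@H](O)/C(C)=C/CC/C(C)=C/CC[C@]1(C)CCc2cc(O)cc(C)c2O1 | target

## Summary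

Total steps: 14. Longest linear sequence: 10 (Steps 1–8, 13, 14).

Steps most likely to fail, with fallbacks:

1. **Step 13 (decarboxylative alkenylation; unactivated primary acid, functionalised alkenylzinc in excess).** Fallback: convert acid **10** to the C6' primary iodide by iododecarboxylation (Barton ester/CHI3), then t-BuLi/B-methoxy-9-BBN and a Pd-catalysed B-alkyl Suzuki coupling with **15** as the limiting partner.
2. **Step 12 (carboalumination of an α-branched propargylic silyl ether).** Fallback: Cu-catalysed syn-methylboration of **14** (B2pin2, MeI, CuCl/Xantphos, NaOt-Bu) to the (E)-2-methylalkenyl boronate, then iododeboronation (NaOMe, I2) to **15**.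
3. **Step 5 (Pd C–O closure on a di-ortho-substituted aryl bromide).** Fallback: couple the linalool-derived borane with 1-bromo-2,5-dimethoxy-3-methylbenzene, oxidise with CAN to the quinone, reduce (Na2S2O4) and cyclodehydrate with cat. TsOH, then silylate to **7**. This closure is reported to go with retention (tertiary OH attacks the ring carbon), but that is from memory and would need checking on this substrate.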